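Do not take a flat curve for a finished reaction; first ask what became of the rate.

| flask | substrate | coupling partner | free catalyst | second catalyst | temperature | remark | time |
|---|---|---|---|---|---|---|---|
| delta | 0.010 M | 0.013 M | 0.14 mM | 0.25 mM | 35 °C | the very flask that is asked about, followed so far |  |
| theta | 0.010 M | 0.013 M | 0.14 mM | 0.25 mM | 41 °C | run made earlier |  |
| flask | 0.010 M | 0.0130 M | 0.14 mM | 0.25 mM | 35 °C |  | 2.0 h |

- delta (time / min: target / %): 10.0: 65.5; 15.0: 74.0; 20.0: 75.5; 30.0: 75.4; 50.0: 75.2; 80.0: 77.1; 120: 76.6
- theta (time / min: target / %): 10.0: 57.7; 15.0: 58.8; 20.0: 59.0; 30.0: 60.5; 50.0: 58.0; 80.0: 60.5; 120: 61.0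

(readings scatter by 1 percentage point)

- removed target is counted in
- "the catalyst" is free catalyst with its forms; second catalyst is a second catalyst
- additions bring no volume worth counting

- south: at 2.0 h add coupling partner, 100 % of the amount charged, then wait 40 min
- north: change nothing and wait 40 min more
- north-west: at 2.0 h take out 90 % of the target then present, then wait 40 min
- north-east: at 2.0 h raise the temperature by 25 K, then wait 40 min
- west: at 2.0 h add free catalyst, 100 % of the amount charged, then wait 40 min

* target, in percent of the substrate first charged, at 2.0 h
* the remedy with the largest gain of target, or "none" below 2 percentage points (south / north / north-west / north-east / west / none)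
* target present, with what was taken out counted in, in percent of the substrate first charged, after north-east
* target present, with what was taken out counted in, in percent of the substrate first charged, after west

Delta is this very flask, and theta is the same recipe run 6.00 K hotter. Take the five readings from 20.0 min on as each plateau: delta stands at 76.0 %, theta at 59.8 %.

Work in powers of ten. Call the reach the common logarithm of the charge over what is not yet target, that is, the powers of ten a flask gets through before it stops:

delta: 0.619
theta: 0.396, smaller by a factor 1.56

Now follow the rate in delta, as reach gained per minute: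

up to 10.0 min: 0.0462 min⁻¹
up to 15.0 min: 0.0246 min⁻¹, slower by 1.88
up to 20.0 min: 0.00516 min⁻¹, slower by 4.77
up to 120 min: 2.00 × 10⁻⁴ min⁻¹, slower by 25.9

The last two rates rest on gains of 1.5 percentage points and 1.1 points, against a scatter of 1 point. Together the factors take 2.36 powers of ten off the rate. At the last rate, 40 min more brings 0.44 points, less than the mark of 2 points.

So I say 76.0 % now. These readings leave open an equilibrium or lost catalyst; I judge the catalyst lost, and on that judgement I put north-east at 76.0 % too. A repeat charge of free catalyst should then buy the same reach again:

target after west = 94.2 %, a gain of 18 points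

The ratio c(coupling partner)/c(substrate) is 1.30, more than that share, so substrate stays the limiting reagent.

The forecast says 76 % now, west as best, 76 % after north-east and 90 % after west, lower than my figure, reasoning that “Fresh catalyst should then restart the reaction”.

The flask gives 75.5 % at 2.0 h, 75.5 % after north-east and 92.1 % after west, a gain of 17 points.

    coupling partner + free catalyst → spent catalyst B (k = 0.153 L mol⁻¹ s⁻¹, Ea = 45.0 kJ mol⁻¹)
    free catalyst → spent catalyst A (k = 0.00594 s⁻¹, Ea = 85.0 kJ mol⁻¹)
    coupling partner + catalyst intermediate → second catalyst + target (k = 50.8 L mol⁻¹ s⁻¹, Ea = 38.0 kJ mol⁻¹)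
    second catalyst + open intermediate ⇌ catalyst intermediate (K = 60.0 L mol⁻¹, k = 343 L mol⁻¹ s⁻¹, Ea = 39.0 kJ mol⁻¹, ΔH = −28.0 kJ mol⁻¹)
    substrate + free catalyst ⇌ free catalyst + open intermediate (K = 0.680, k = 389 L mol⁻¹ s⁻¹, Ea = 46.0 kJ mol⁻¹, ΔH = −42.0 kJ mol⁻¹)
    (constants at 35 °C)

At 120 min free catalyst stands at 0 %, with 78.5 % as spent catalyst A and 21.5 % as spent catalyst B. The repeat charge added a reach of 0.492, less than the 0.619 of the first. Take one further flask, the same recipe run at 60 °C from the start, and stretch the factor 1.56 over the 25.0 K from delta: its reach comes to 0.0960, its target to 19.8 %, and at 120 min that flask holds 22.8 %.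

Readings and results are simulated for substances that don't exist; scatter was added.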